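In the north-west run, at 8.00 min, the readings show 17.2% substrate and 28.2% target, so 54.6% of the substrate charged reads as neither. Target therefore trails the loss of substrate, and we reckon with the fraction left, L, since one minus L is a ceiling on target.

in all of them: substrate 1.5 M (in portions, 4); catalyst 1 mol%
- north-west: partner 0.60 equiv; temperature 38 °C; run made earlier; portions every 25 s
- north: partner 0.90 equiv; temperature 65 °C; run made earlier; portions every 25 s
- Tuesday's: partner 1.20 equiv; temperature 75 °C; the portions of substrate follow each other after 25 s, the first at the start; time 8.0 min
- Saturday's: partner 1.20 equiv; temperature 50 °C; the portions of substrate follow each other after 25 s, the first at the start; time 8.0 min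
- Monday's: partner 1.20 equiv; temperature 25 °C; the portions of substrate follow each other after 25 s, the first at the start; time 8.0 min

| run | time / min | target / % | substrate / % |
|---|---|---|---|
| north-west | 4.00 | 11.1 | 46.1 |
| north-west | 8.00 | 28.2 | 17.2 |
| north-west | 15.0 | 47.6 | 3.6 |
| north-west | 25.0 | 54.3 | 0 |
| north-west | 50.0 | 61.6 | 1.1 |
| north | 1.00 | 10.0 | 31.1 |
| north | 2.00 | 31.2 | 12.9 |
| north | 4.00 | 60.8 | 1.8 |
| north | 6.00 | 71.9 | 0 |
| north | 12.0 | 83.0 | 0.7 |

(standard deviation of a reading: 1 percentage point)

1. the best flask by amount of target, in percent of the substrate charged; "all alike" if 1.5 percentage points covers them all (Tuesday's / Saturday's / Monday's / all alike)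
2. amount of target at the end, in percent of the substrate charged, Tuesday's
3. amount of target at the end, in percent of the substrate charged, Saturday's
4. amount of target at the end, in percent of the substrate charged, Monday's

- the analysis behind the earlier runs scatters by 1 percentage point, standard deviation

A bench rule treats the 4 portions as one charge made at their mean time, τ = 37.5 s. Then the fraction left at a time t after the feed has ended is L = exp(−k(t − τ)), where k is a pseudo-first-order constant holding the fixed catalyst loading. The reading above gives k = 0.239 min⁻¹ at 38 °C, and the north run at 2.00 min gives 1.49 min⁻¹ at 65 °C.

The rule takes the exponential of an average for the average of exponentials, so it holds while the feed span, 1.25 min, is short against the inverse of k. The product of k and that span is 0.299 in the north-west run but 1.86 in the north run, which is larger and past the border, so the north constant reads low.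

The two constants give an activation energy E = 59.3 kJ mol⁻¹, low for the same reason. For Saturday's this gives k = 0.559 min⁻¹ and L = 1.62%. For Monday's it gives k = 0.0878 min⁻¹ and L = 52.3%, on the low side. The ceilings on target in Saturday's and Monday's are thus 98.4% and 47.7%. Tuesday's is hotter than the north run, so it lies past the border as well, and we give it no L. We commit to Tuesday's first and to Monday's last, well under its ceiling.

The forecast names Tuesday's, with 94% (86% to 98%), 73% (66% to 79%) and 25% (18% to 32%) of target, and its hottest figure “assumes no new side reaction above the tested range”; these are target figures, where ours are ceilings.

The flasks give 94.9% for Tuesday's, 74.9% for Saturday's and 18.4% for Monday's.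

    substrate + catalyst → catalyst + intermediate (k = 0.670 L mol⁻¹ s⁻¹, Ea = 64.0 kJ mol⁻¹)
    partner + catalyst + intermediate → catalyst + target (k = 0.290 L² mol⁻² s⁻¹, Ea = 36.0 kJ mol⁻¹)
    (constants at 50 °C)

Substrate left at 8.00 min is 1.2% in Saturday's against our 1.62%, and 55% in Monday's against our 52.3%. The first step carries catalyst to the first power, so for Saturday's neighbour with 0.6 mol% of catalyst L becomes 8.42%, and that flask holds 7.0%. In Saturday's, half of the first step's turnover is done by 1.82 min, but half of the second step's takes until 3.39 min, which is later. At 8.00 min the intermediate in Saturday's still holds 23.9%.

(The numbers in the tables are simulated from invented constants; scatter was added.)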